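**Strategy**

Germacrane numbering: the furanone ring is O–C10–C1(=O)–C2=C3. This ring is a vinylogous ester, so C3 is an acyl carbon and C2 the α-carbon of the C1 ketone. Everything rests on disconnecting C2–C3 in the Claisen sense, which unfolds the target into a nine-membered lactone (O–C3(=O)–C4=C5–C6–C7–C8–C9–C10) bearing an acetyl group (C1–C2) on C10. In the key step the acetyl enolate attacks the lactone carbonyl; acyl transfer and dehydration close the furanone ring and, by one-atom ring expansion, the ten-membered carbocycle in one operation. The lactone comes from ring-closing metathesis of a methacrylate (C3, C4, C15); two chromium-mediated allylations and a Mitsunobu inversion set C8, C7 and C6.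

Key step: step 13

Numbering remark: C1 ketone, C2=C3, C4(C15)=C5, C6 acyloxy carbon, C7, C8 lactone carbinol, C9, C10(C14), C11(=C13), C12 lactone carbonyl.

Assumption: the sense of induction of the two chiral catalysts (steps 2 and 4) is taken from the closest precedents of each catalyst class; should a test run show the opposite sense, the mirror-image ligand is used and nothing else changes.

**Route**

Step 1
Reactants: 1 S-ethyl thioacetate
Product: 2 1-(ethylsulfanyl)-1-(trimethylsilyloxy)ethene
Conditions: LiN(iPr)2, THF, −78 °C; then Me3SiCl, −78 °C → rt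
Reagents that add atoms: chlorotrimethylsilane, C[Si](C)(C)Cl
Why: Kinetic deprotonation of the thioester and O-silylation of the lithium enolate should give the silyl ketene S,O-acetal (enol silane formation); no stereocenter is involved.

Step 2
Reactants: 2 1-(ethylsulfanyl)-1-(trimethylsilyloxy)ethene; 3 butane-2,3-dione
Product: 5 S-ethyl (3S)-3-hydroxy-3-methyl-4-oxopentanethioate, via trimethylsilyl ether 4 (not isolated)
Conditions: Cu(OTf)2 (10 mol %), (S,S)-2,2'-isopropylidenebis(4-tert-butyl-2-oxazoline) (11 mol %), excess 3, THF, −78 °C; then 1 M HCl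
Reagents that add atoms: none
Why: Catalytic enantioselective Mukaiyama aldol addition: the diketone chelates the square-planar divalent copper bis(oxazoline) complex, a tert-butyl group shields one face of the bound carbonyl and the enol silane adds to the open face, which should set C10 as S under catalyst control, the excess of diketone holding the reaction at mono-addition.

Step 3
Reactants: 5 S-ethyl (3S)-3-hydroxy-3-methyl-4-oxopentanethioate
Product: 6 (3S)-3-hydroxy-3-methyl-4-oxopentanal
Conditions: Et3SiH, 10% Pd on carbon, acetone, rt; used crude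
Reagents that add atoms: none
Why: Fukuyama reduction should convert the thioester into the aldehyde by palladium-mediated hydride transfer from the silane while the ketone and the tertiary alcohol stay untouched; C10 is not affected.

Step 4
Reactants: 6 (3S)-3-hydroxy-3-methyl-4-oxopentanal; 7 methyl 2-(bromomethyl)acrylate
Product: 10 (5R)-5-[(2S)-2-hydroxy-2-methyl-3-oxobutyl]-3-methylideneoxolan-2-one, via silyl ether 8 (not isolated), via hydroxy ester 9 (not isolated)
Conditions: CrCl2 (10 mol %), 3,6-di-tert-butyl-1,8-bis[(4R)-4-isopropyl-4,5-dihydro-1,3-oxazol-2-yl]-9H-carbazole (12 mol %), iPr2NEt (30 mol %), Mn powder, Me3SiCl, THF, rt; then 1 M HCl, THF, rt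
Reagents that add atoms: none
Why: Catalytic asymmetric Nozaki–Hiyama–Kishi 2-(alkoxycarbonyl)allylation: the allylchromium adds through its γ-carbon to the aldehyde and not to the hindered ketone, the chiral ligand should direct C–C bond formation to the Re face and so set C8 (descriptor R in 10, the spatial arrangement of C8 in the target), and the acid work-up removes the silyl group and closes the α-methylene-γ-butyrolactone.

Step 5
Reactants: 10 (5R)-5-[(2S)-2-hydroxy-2-methyl-3-oxobutyl]-3-methylideneoxolan-2-one
Product: 12 (5S)-3-(bromomethyl)-5-[(2S)-2-hydroxy-2-methyl-3-oxobutyl]furan-2(5H)-one, via dibromide 11 (not isolated)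
Conditions: Br2, CH2Cl2, 0 °C; then Et3N, 0 °C; used at once
Reagents that add atoms: bromine, BrBr
Why: Bromine addition to the exocyclic alkene followed by E2 dehydrobromination toward the ring should give the conjugated butenolide carrying the allylic bromide; no stereocenter is created, and short exposure to the mild amine at 0 °C should leave C8 and the hindered tertiary alcohol untouched.

Step 6
Reactants: 12 (5S)-3-(bromomethyl)-5-[(2S)-2-hydroxy-2-methyl-3-oxobutyl]furan-2(5H)-one; 13 acrolein
Product: 14 (4S,5S)-4-[(1R)-1-hydroxyprop-2-en-1-yl]-5-[(2S)-2-hydroxy-2-methyl-3-oxobutyl]-3-methylideneoxolan-2-one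
Conditions: CrCl2 (3 equiv), THF, 0 °C → rt
Reagents that add atoms: none
Why: Nozaki–Hiyama–Kishi allylation: the trivalent allylchromium should add 1,2 to the aldehyde (far faster than to the hindered ketone) with allyl transposition through C7 on the face anti to the C8 side chain (C7 set by the ring, trans-lactone), and the chair transition state of the ring-locked E-type allyl unit should give the anti carbinol, that is the 6R epimer that step 10 inverts.

Step 7
Reactants: 15 methyl angelate
Product: 16 (2Z)-2-methylbut-2-en-1-ol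
Conditions: iBu2AlH, CH2Cl2, −78 → 0 °C; aqueous potassium sodium tartrate
Reagents that add atoms: none
Why: 1,2-Reduction of the enoate by the aluminium hydride should give the allylic alcohol with the Z geometry retained.

Step 8
Reactants: 16 (2Z)-2-methylbut-2-en-1-ol
Product: 17 [(2R,3S)-2,3-dimethyloxiran-2-yl]methanol
Conditions: Ti(OiPr)4 (10 mol %), D-(−)-diethyl tartrate (12 mol %), tBuOOH, 4 Å molecular sieves, CH2Cl2, −20 °C
Reagents that add atoms: tert-butyl hydroperoxide, CC(C)(C)OO
Why: Sharpless asymmetric epoxidation: the titanium tartrate complex delivers oxygen to one face of the allylic alcohol under reagent control (D-(−)-tartrate for the 2R,3S epoxy alcohol), and the Z alkene fixes the cis relation of C1 and the C3 methyl group.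

Step 9
Reactants: 17 [(2R,3S)-2,3-dimethyloxiran-2-yl]methanol
Product: 18 (2S,3S)-2,3-dimethyloxirane-2-carboxylic acid
Conditions: RuCl3 (2 mol %), NaIO4, MeCN/EtOAc/H2O, 0 °C → rt
Reagents that add atoms: water, O
Why: Catalytic RuO4 oxidation (RuCl3, NaIO4) should take the primary alcohol through the aldehyde hydrate to the acid without touching the epoxide; both centers are retained, and the C2 descriptor changes to S only by priority.

Step 10
Reactants: 14 (4S,5S)-4-[(1R)-1-hydroxyprop-2-en-1-yl]-5-[(2S)-2-hydroxy-2-methyl-3-oxobutyl]-3-methylideneoxolan-2-one; 18 (2S,3S)-2,3-dimethyloxirane-2-carboxylic acid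
Product: 19 (1S)-1-[(2S,3R)-2-[(2S)-2-hydroxy-2-methyl-3-oxobutyl]-4-methylidene-5-oxooxolan-3-yl]prop-2-en-1-yl (2S,3S)-2,3-dimethyloxirane-2-carboxylate
Conditions: PPh3, diisopropyl azodicarboxylate, toluene, 0 °C → rt
Reagents that add atoms: none
Why: Mitsunobu esterification: the secondary allylic alcohol is activated as its oxyphosphonium ion and displaced by the carboxylate with inversion (SN2), which installs the side chain and sets C6 as S in one step, while the tertiary alcohol cannot be activated.

Step 11
Reactants: 19 the C6 epoxyangelate with free tertiary ketol; 20 methacryloyl chloride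
Product: 21 (1S)-1-[(2S,3R)-2-[(2S)-2-methyl-2-(2-methylprop-2-enoyloxy)-3-oxobutyl]-4-methylidene-5-oxooxolan-3-yl]prop-2-en-1-yl (2S,3S)-2,3-dimethyloxirane-2-carboxylate
Conditions: Et3N, DMAP, CH2Cl2, 0 °C → rt
Reagents that add atoms: none
Why: DMAP-catalysed acylation of the tertiary α-ketol by the acid chloride should give the α-acyloxy ketone needed for the key step; no stereocenter is touched.

Step 12
Reactants: 21 methacrylate triene
Product: 22 nine-membered (Z)-enoate lactone carrying the C10 acetyl group
Conditions: second-generation Hoveyda–Grubbs catalyst RuCl2(H2IMes)(=CH-C6H4-2-OiPr) (15 mol %), toluene (1 mM), 100 °C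
Reagents that add atoms: none
Why: Ring-closing metathesis: the catalyst should load on the monosubstituted C5 vinyl group and close onto the methacrylate (the 1,1-disubstituted α-methylene lactone is inert), helped by the quaternary C10 and the trans-fused lactone, and the nine-membered ring allows only the Z C4=C5 alkene, so the geometry is set by ring strain.

Step 13
Reactants: 22 nine-membered (Z)-enoate lactone carrying the C10 acetyl group
Product: 25 CNP0258430.1 (target), via ring-expanded hydroxy diketone 23 (not isolated), via bridged hemiketal 24 (not isolated)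
Conditions: LiN(SiMe3)2 (1.1 equiv), THF, −78 → −30 °C; AcOH; then camphorsulfonic acid (20 mol %), 4 Å molecular sieves, CH2Cl2, rt
Reagents that add atoms: none
Why: LiN(SiMe3)2 can deprotonate only the acetyl methyl group (C10 is quaternary), and the resulting C2 enolate sits one oxygen away from the lactone carbonyl C3, so it should add 5-exo-trig to give the bridged tetrahedral alkoxide, whose collapse transfers the acyl group from O10 to C2 and turns the nine-membered lactone into the ten-membered 10-hydroxy-1,3-diketone 23 (ring expansion by one atom). On acidification the C10 hydroxyl recloses onto C3 (5-exo-trig, hemiketal 24) and water is lost toward C2, which gives the vinylogous ester (the 3(2H)-furanone) irreversibly. The closest known reaction type is the Baker–Venkataraman-type intramolecular Claisen acyl transfer of α-acyloxy ketones followed by acid cyclodehydration of the α'-hydroxy-1,3-diketone, the classical 3(2H)-furanone synthesis, here run on a lactone so that the same C2–C3 bond also closes the carbocycle. No stereocenter is created: C6, C7, C8 and C10 are untouched, the Z geometry of C4=C5 is carried over from 22 and the geometry of C2=C3 is fixed by the five-membered ring. The step needs 1,2- rather than 1,4-addition to the enoate (five- against seven-membered ring) and chemoselectivity over the α-methylene lactone and the epoxy ester, which the proximity of C3, the low temperature and one equivalent of a hindered, non-nucleophilic amide should secure.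

**Compound list**

1 | S-ethyl thioacetate | CC(=O)SCC | starting material
2 | 1-(ethylsulfanyl)-1-(trimethylsilyloxy)ethene | C=C(O[Si](C)(C)C)SCC | intermediate
3 | butane-2,3-dione | CC(=O)C(C)=O | starting material
4 | S-ethyl (3S)-3-methyl-4-oxo-3-(trimethylsilyloxy)pentanethioate (not isolated) | CC(=O)[C@@](C)(O[Si](C)(C)C)CC(=O)SCC | intermediate
5 | S-ethyl (3S)-3-hydroxy-3-methyl-4-oxopentanethioate | CC(=O)[C@@](C)(O)CC(=O)SCC | intermediate
6 | (3S)-3-hydroxy-3-methyl-4-oxopentanal | CC(=O)[C@@](C)(O)CC=O | intermediate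
7 | methyl 2-(bromomethyl)acrylate | C=C(CBr)C(=O)OC | starting material
8 | methyl (4R,6S)-6-hydroxy-6-methyl-2-methylidene-7-oxo-4-(trimethylsilyloxy)octanoate (not isolated) | C=C(C[C@@H](O[Si](C)(C)C)C[C@](C)(O)C(C)=O)C(=O)OC | intermediate
9 | methyl (4R,6S)-4,6-dihydroxy-6-methyl-2-methylidene-7-oxooctanoate (not isolated) | C=C(C[C@@H](O)C[C@](C)(O)C(C)=O)C(=O)OC | intermediate
10 | (5R)-5-[(2S)-2-hydroxy-2-methyl-3-oxobutyl]-3-methylideneoxolan-2-one | C=C1C[C@H](C[C@](C)(O)C(C)=O)OC1=O | intermediate
11 | (5S)-3-bromo-3-(bromomethyl)-5-[(2S)-2-hydroxy-2-methyl-3-oxobutyl]oxolan-2-one, both C3 epimers (not isolated) | BrCC1(Br)C[C@H](C[C@](C)(O)C(C)=O)OC1=O | intermediate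
12 | (5S)-3-(bromomethyl)-5-[(2S)-2-hydroxy-2-methyl-3-oxobutyl]furan-2(5H)-one | BrCC1=C[C@H](C[C@](C)(O)C(C)=O)OC1=O | intermediate
13 | acrolein (prop-2-enal) | C=CC=O | starting material
14 | (4S,5S)-4-[(1R)-1-hydroxyprop-2-en-1-yl]-5-[(2S)-2-hydroxy-2-methyl-3-oxobutyl]-3-methylideneoxolan-2-one | C=C1C(=O)O[C@@H](C[C@](C)(O)C(C)=O)[C@@H]1[C@H](O)C=C | intermediate
15 | methyl angelate, methyl (2Z)-2-methylbut-2-enoate | C/C=C(/C)C(=O)OC | starting material
16 | (2Z)-2-methylbut-2-en-1-ol | C/C=C(/C)CO | intermediate
17 | [(2R,3S)-2,3-dimethyloxiran-2-yl]methanol | OC[C@@]1(C)O[C@H]1C | intermediate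
18 | (2S,3S)-2,3-dimethyloxirane-2-carboxylic acid (epoxyangelic acid) | OC(=O)[C@@]1(C)O[C@H]1C | intermediate
19 | (1S)-1-[(2S,3R)-2-[(2S)-2-hydroxy-2-methyl-3-oxobutyl]-4-methylidene-5-oxooxolan-3-yl]prop-2-en-1-yl (2S,3S)-2,3-dimethyloxirane-2-carboxylate | C=C1C(=O)O[C@@H](C[C@](C)(O)C(C)=O)[C@@H]1[C@@H](OC(=O)[C@@]2(C)O[C@H]2C)C=C | intermediate
20 | methacryloyl chloride | C=C(C)C(Cl)=O | starting material
21 | (1S)-1-[(2S,3R)-2-[(2S)-2-methyl-2-(2-methylprop-2-enoyloxy)-3-oxobutyl]-4-methylidene-5-oxooxolan-3-yl]prop-2-en-1-yl (2S,3S)-2,3-dimethyloxirane-2-carboxylate | C=C1C(=O)O[C@@H](C[C@](C)(OC(=O)C(C)=C)C(C)=O)[C@@H]1[C@@H](OC(=O)[C@@]2(C)O[C@H]2C)C=C | intermediate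
22 | bicyclic dilactone: nine-membered lactone ring O–C3(=O)–C4(CH3)=C5–C6–C7–C8–C9–C10 with Z alkene, acetyl and methyl on C10 (S), (2S,3S)-epoxyangelate on C6 (S), α-methylene-γ-butyrolactone trans-fused at C7 (R) and C8 (S) | C=C1C(=O)O[C@H]2C[C@@](C)(C(C)=O)OC(=O)/C(C)=C\[C@H](OC(=O)[C@@]3(C)O[C@H]3C)[C@H]12 | intermediate
23 | ten-membered carbocycle C1–C10 with C1 and C3 ketones, free C10 hydroxyl (10S), Z C4=C5, same lactone and ester as 22 (not isolated) | C=C1C(=O)O[C@H]2C[C@](C)(O)C(=O)CC(=O)/C(C)=C\[C@H](OC(=O)[C@@]3(C)O[C@H]3C)[C@H]12 | intermediate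
24 | hemiketal of 23 with an O bridge from C10 to C3, C3 bearing OH, both C3 epimers (not isolated) | C=C1C(=O)O[C@H]2C[C@]3(C)OC(O)(CC3=O)/C(C)=C\[C@H](OC(=O)[C@@]4(C)O[C@H]4C)[C@H]12 | intermediate
25 | CNP0258430.1: 3(2H)-furanone-bridged (4Z)-germacranolide, 8,12-olide (7R,8S, trans), 10S, 6S-O-[(2S,3S)-2,3-dimethyloxirane-2-carbonyl] | C=C1C(=O)O[C@H]2C[C@]3(C)OC(=CC3=O)/C(C)=C\[C@H](OC(=O)[C@@]3(C)O[C@H]3C)[C@H]12 | target

**Step count and risks**

Total step count: 13. Longest linear sequence: 10 steps (steps 1–6 and 10–13).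

Steps most likely to fail:

1. Step 13. The amide base or the ketone enolate may add to the α-methylene lactone (conjugate addition, oligomerisation) faster than the acyl transfer takes place. The fallback sets out from 22 and comes back at 25. The exocyclic alkene is masked as its Michael adduct with dimethylamine (Me2NH, THF, 0 °C) to give amino lactone F1. The same base and acid sequence then runs through hydroxy diketone F2 and hemiketal F3 to amino furanone F4. Quaternisation with MeI gives ammonium iodide F5, and aqueous NaHCO3 eliminates trimethylamine to restore the methylene lactone, which gives 25.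

2. Step 12. Closure of the strained nine-membered ring may be slower than cross-metathesis between two molecules at the vinyl group, so that oligomers form. The fallback sets out from 21 and comes back at 25, with the order of the two ring closures inverted. The acyl transfer and dehydration are run on open-chain 21 (LiN(SiMe3)2, THF, −78 °C; then camphorsulfonic acid) and pass through hydroxy diketone F6 and hemiketal F7 to isopropenyl furanone F8, so that the C2–C3 bond closes only the furanone ring. Ring-closing metathesis of F8 with the same ruthenium catalyst then closes the ten-membered carbocycle at C4=C5 onto the rigid furanone and gives 25.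

3. Step 10. SN2' transposition, elimination or no displacement at all may occur, because both the allylic carbinol and the α-quaternary acid are hindered. The fallback sets out from 14 and comes back at 19, with inversion and acylation separated. A Mitsunobu reaction with the small and more acidic chloroacetic acid gives inverted chloroacetate F9. Thiourea and NaHCO3 in EtOH remove the chloroacetyl group to give 6S alcohol F10. Yamaguchi esterification (2,4,6-trichlorobenzoyl chloride, Et3N, DMAP) with acid 18 then acylates the secondary alcohol with retention and gives 19.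

**Further compounds**

F1 | step 13 | dimethylamine adduct of 22 at C13, both C11 epimers | CN(C)CC1C(=O)O[C@H]2C[C@@](C)(C(C)=O)OC(=O)/C(C)=C\[C@H](OC(=O)[C@@]3(C)O[C@H]3C)[C@H]12
F2 | step 13 | dimethylamine adduct of hydroxy diketone 23 | CN(C)CC1C(=O)O[C@H]2C[C@](C)(O)C(=O)CC(=O)/C(C)=C\[C@H](OC(=O)[C@@]3(C)O[C@H]3C)[C@H]12
F3 | step 13 | dimethylamine adduct of hemiketal 24 | CN(C)CC1C(=O)O[C@H]2C[C@]3(C)OC(O)(CC3=O)/C(C)=C\[C@H](OC(=O)[C@@]4(C)O[C@H]4C)[C@H]12
F4 | step 13 | dimethylamine adduct of 25 | CN(C)CC1C(=O)O[C@H]2C[C@]3(C)OC(=CC3=O)/C(C)=C\[C@H](OC(=O)[C@@]4(C)O[C@H]4C)[C@H]12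
F5 | step 13 | trimethylammonium iodide from F4 | C[N+](C)(C)CC1C(=O)O[C@H]2C[C@]3(C)OC(=CC3=O)/C(C)=C\[C@H](OC(=O)[C@@]4(C)O[C@H]4C)[C@H]12.[I-]
F6 | step 12 | open-chain hydroxy diketone from 21 (C10 hydroxyl free, C3 ketone bearing isopropenyl) | C=C1C(=O)O[C@@H](C[C@](C)(O)C(=O)CC(=O)C(C)=C)[C@@H]1[C@@H](OC(=O)[C@@]2(C)O[C@H]2C)C=C
F7 | step 12 | 5-hydroxy-5-isopropenyl-dihydrofuran-3-one hemiketal from F6 | C=C1C(=O)O[C@@H](C[C@]2(C)OC(O)(CC2=O)C(C)=C)[C@@H]1[C@@H](OC(=O)[C@@]3(C)O[C@H]3C)C=C
F8 | step 12 | (1S)-1-[(2S,3R)-2-{[(2S)-2-methyl-3-oxo-5-(prop-1-en-2-yl)-2,3-dihydrofuran-2-yl]methyl}-4-methylidene-5-oxooxolan-3-yl]prop-2-en-1-yl (2S,3S)-2,3-dimethyloxirane-2-carboxylate | C=C1C(=O)O[C@@H](C[C@]2(C)OC(C(C)=C)=CC2=O)[C@@H]1[C@@H](OC(=O)[C@@]3(C)O[C@H]3C)C=C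
F9 | step 10 | (1S)-1-[(2S,3R)-2-[(2S)-2-hydroxy-2-methyl-3-oxobutyl]-4-methylidene-5-oxooxolan-3-yl]prop-2-en-1-yl chloroacetate | C=C1C(=O)O[C@@H](C[C@](C)(O)C(C)=O)[C@@H]1[C@@H](OC(=O)CCl)C=C
F10 | step 10 | (4S,5S)-4-[(1S)-1-hydroxyprop-2-en-1-yl]-5-[(2S)-2-hydroxy-2-methyl-3-oxobutyl]-3-methylideneoxolan-2-one | C=C1C(=O)O[C@@H](C[C@](C)(O)C(C)=O)[C@@H]1[C@@H](O)C=C
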